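**Retrosynthetic overview**
1. The target is read as 3β-angeloyloxy-4β-acetoxy-7α-hydroxyeudesm-11-en-8-one, (3S,4R,5R,7S,10R). It is a trans-decalin with 10β-CH3 and 5α-H, a cis 3β(equatorial)/4β(axial) diester, 4α-CH3, an axial 7α-OH and an equatorial 7β-isopropenyl group.
2. The feature used is the vicinal pair C5 (CH) and C10 (C–CH3) on ring B. Their ring-A bonds C4–C5 and C1–C10 are trans, which is the geometry of (E)-OHC–C(CH3)=CH–COCH3. The O7/O8 pair of ring B corresponds to the enol silane left by a 2-silyloxybutadiene.
3. Ring B is made first, by a catalytic enantioselective Diels–Alder reaction that forms C5–C6 and C9–C10.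
4. Ring A is made second: formyl C1 is extended by C2–C3 (Wittig), the enal is reduced at C=C, and C3–C4 is closed by a SmI2 pinacol coupling to the cis-diol.
5. End game: Rubottom oxygenation at C8, isopropenyl addition to the C7 ketone, oxidation at C8, acetate delivered to O4 through a cyclic orthoacetate, angelate placed on O3.

Key step: step 3

Numbering: eudesmane numbering is used throughout (ring A = C1–C5 and C10; ring B = C5–C10; C14 = CH3 on C10; C15 = CH3 on C4).
Assumption: the sense of induction in step 3 is assigned from the formyl C–H···O binding model for α-methyl enals. If this dienophile responds in the opposite sense, the equally available (R)-configured oxazaborolidine is used instead.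

Step 1
Reactants: 1 methylglyoxal (40 % in water); 2 2-(triphenylphosphoranylidene)propanal
Product: 3 (E)-2-methyl-4-oxopent-2-enal
Conditions: 1 (1.5 equiv), slow addition of 2, CH2Cl2/H2O, 0 °C → rt
Reagents that add atoms: none
Why: Wittig olefination of an α-methyl stabilised ylide at the aldehyde carbon of 1, which is far more electrophilic than its ketone or the enal product, should give the (E)-trisubstituted alkene in one operation and avoids olefinating a ketone with an unreactive acyl ylide.

Step 2
Reactants: 4 methyl vinyl ketone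
Product: 5 2-(triisopropylsilyloxy)buta-1,3-diene
Conditions: iPr3SiOTf, Et3N, Et2O, 0 °C → rt
Reagents that add atoms: triisopropylsilyl triflate, CC(C)[Si](C(C)C)(C(C)C)OS(=O)(=O)C(F)(F)F
Why: Soft enolisation with O-silylation of the methyl ketone, which can enolise only towards CH3, is the standard entry to 2-silyloxydienes.

Step 3
Reactants: 3 (E)-2-methyl-4-oxopent-2-enal; 5 2-(triisopropylsilyloxy)buta-1,3-diene
Product: 6 (1R,6R)-6-acetyl-1-methyl-4-(triisopropylsilyloxy)cyclohex-3-ene-1-carbaldehyde (acetyl and formyl trans)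
Conditions: (S)-3,3-diphenyl-1-(o-tolyl)tetrahydro-1H,3H-pyrrolo[1,2-c][1,3,2]oxazaborole (20 mol %), Tf2NH (17 mol %), 5 (1.5 equiv), CH2Cl2, −78 °C; Et3N quench
Reagents that add atoms: none
Why: The N-protonated oxazaborolidine binds the formyl oxygen of 3 (the least hindered lone pair, held further by a formyl C–H···O contact), which lowers the LUMO of the C5=C10 alkene and places its largest coefficient on C5, the carbon β to the bound aldehyde. The closest known reaction type is the oxazaborolidinium-catalysed enantioselective Diels–Alder reaction of α-methyl-β-substituted enals, β-alkoxycarbonyl ones included, with 2-silyloxybutadienes and related dienes. Ring B is closed by an intermolecular, concerted but asynchronous [4+2] cycloaddition in which the nucleophilic CH2 terminus of the enol silane (C6) bonds first to C5 and C9–C10 follows. C5 and C10 are fixed relative to each other by suprafacial addition to the (E)-alkene, so that acetyl and formyl end up trans; their absolute sense comes from the catalyst, whose neighbouring phenyl group covers one face so that the diene reaches the Re face at C10 (also Re at C5). The step needs orientation by the aldehyde rather than the ketone, and selective formyl binding and the lower hindrance of the CH terminus C5 both favour that orientation; endo/exo orientation has no stereochemical consequence because the diene termini carry only hydrogen.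

Step 4
Reactants: 6 Diels–Alder adduct; 7 (triphenylphosphoranylidene)acetaldehyde
Product: 8 (E)-3-[(1S,6R)-6-acetyl-1-methyl-4-(triisopropylsilyloxy)cyclohex-3-en-1-yl]prop-2-enal (same spatial arrangement as 6)
Conditions: 7 (1.3 equiv), toluene, 90 °C
Reagents that add atoms: none
Why: Wittig olefination with a formyl-stabilised ylide under neutral conditions reacts only with the aldehyde C1, leaves the methyl ketone and enol silane untouched, and brings in C2 and C3 as the (E)-enal.

Step 5
Reactants: 8 enal
Product: 9 3-[(1R,6R)-6-acetyl-1-methyl-4-(triisopropylsilyloxy)cyclohex-3-en-1-yl]propanal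
Conditions: Bu3SnH, Pd(PPh3)4 (3 mol %), AcOH, THF, rt
Reagents that add atoms: none
Why: Conjugate reduction by tin hydride under zerovalent-palladium catalysis acts only on the polarised enal C=C, and acetic acid protonates the tin enolate at once so that no aldol closure onto the C4 ketone can begin, while the enol silane, ketone and saturated aldehyde are left alone.

Step 6
Reactants: 9 keto aldehyde
Product: 10 4α,10β-dimethyl-7-(triisopropylsilyloxy)-trans-octal-7-ene-3β,4β-diol (5α-H; 11,12,13-trinoreudesm-7-ene skeleton)
Conditions: SmI2 (2.5 equiv), t-BuOH (2 equiv), THF, −78 °C → rt; H2O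
Reagents that add atoms: none
Why: In this SmI2-mediated intramolecular ketone–aldehyde pinacol coupling both oxygens stay on one samarium centre, so the diol is cis, and the chair-like closure of ring A keeps C15 equatorial (an axial C15 would be 1,3-diaxial to C14), which places O4 axial β and therefore O3 equatorial β.

Step 7
Reactants: 10 enol silane diol
Product: 12 3β,4β-dihydroxy-8α-(triisopropylsilyloxy)-11,12,13-trinoreudesman-7-one, via silyloxy epoxide 11 (not isolated)
Conditions: mCPBA, CH2Cl2, −20 → 0 °C
Reagents that add atoms: mCPBA, O=C(OO)c1cccc(Cl)c1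
Why: In this Rubottom oxidation the peracid attacks the electron-rich C7=C8 bond from the α face, opposite the axial C14 methyl, and the silyloxy epoxide opens to the C7 oxocarbenium ion with 1,4-migration of the silyl group to O8, which leaves the ketone at C7 and an equatorial 8α-silyl ether.

Step 8
Reactants: 12 dihydroxy ketone
Product: 13 3β,4β-(isopropylidenedioxy)-8α-(triisopropylsilyloxy)-11,12,13-trinoreudesman-7-one
Conditions: 2-methoxypropene, pyridinium p-toluenesulfonate (cat.), CH2Cl2, 0 °C → rt
Reagents that add atoms: 2-methoxypropene, C=C(C)OC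
Why: Acid-catalysed acetonide formation is easy for a cis axial/equatorial 1,2-diol and is placed after the Rubottom step so that no acid meets the enol silane.

Step 9
Reactants: 13 ketone; 14 isopropenylmagnesium bromide
Product: 15 3β,4β-(isopropylidenedioxy)-8α-(triisopropylsilyloxy)eudesm-11-en-7α-ol
Conditions: 14 (2 equiv), LaCl3·2LiCl (1 equiv), THF, −78 → 0 °C; H2O
Reagents that add atoms: none
Why: This is a Grignard 1,2-addition to a lanthanum-activated ketone (enolisation suppressed), in which the bulky sp2 nucleophile should enter along the equatorial β trajectory, anti to the 8α-silyloxy group and clear of the axial 5α and 9α hydrogens, to give the axial 7α-alcohol with equatorial isopropenyl.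

Step 10
Reactants: 15 silyl ether
Product: 16 3β,4β-(isopropylidenedioxy)eudesm-11-ene-7α,8α-diol
Conditions: Bu4NF, THF, 0 °C → rt
Reagents that add atoms: none
Why: Fluoride-induced Si–O cleavage removes the only silyl group, and the acetonide and alkene are inert.

Step 11
Reactants: 16 diol
Product: 17 7α-hydroxy-3β,4β-(isopropylidenedioxy)eudesm-11-en-8-one
Conditions: Pr4NRuO4 (5 mol %), N-methylmorpholine N-oxide, 4 Å MS, CH2Cl2, rt
Reagents that add atoms: none
Why: Ley–Griffith oxidation converts the only secondary alcohol into the C8 ketone, the tertiary 7-OH cannot be oxidised, and the relay stereocentre C8 is erased.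

Step 12
Reactants: 17 acetonide
Product: 18 3β,4β,7α-trihydroxyeudesm-11-en-8-one
Conditions: AcOH/H2O 4:1, 45 °C
Reagents that add atoms: none
Why: In this acid hydrolysis of the isopropylidene acetal, ionisation of the tertiary allylic C7–OH is disfavoured by the adjacent C8 carbonyl, which is why the deprotection follows the oxidation.

Step 13
Reactants: 18 triol
Product: 20 4β-acetoxy-3β,7α-dihydroxyeudesm-11-en-8-one, via cyclic methyl orthoacetate 19 (not isolated)
Conditions: MeC(OMe)3, pyridinium p-toluenesulfonate (cat.), CH2Cl2, rt; then AcOH/H2O 4:1, 0 °C → rt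
Reagents that add atoms: trimethyl orthoacetate, COC(C)(OC)OC; water, O
Why: Orthoester exchange engages only the cis-3,4-diol, and kinetic hydrolysis of the ring-fused 2-methoxy-1,3-dioxolane through its hemiorthoester releases the equatorial, less substituted O3 and leaves the acyl group on the axial tertiary O4, so the hindered 4-OH is acetylated without touching the tertiary 7-OH.

Step 14
Reactants: 20 hydroxy acetate; 21 angelic acid ((Z)-2-methylbut-2-enoic acid)
Product: 22 3β-angeloyloxy-4β-acetoxy-7α-hydroxyeudesm-11-en-8-one (CNP0381775.1)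
Conditions: 21, 2,4,6-Cl3C6H2COCl, Et3N, toluene, rt; then 20, 80 °C
Reagents that add atoms: none
Why: Yamaguchi-type mixed-anhydride esterification run without a nucleophilic pyridine catalyst transfers the angeloyl group without Z→E isomerisation, and only the secondary 3β-OH is reactive enough, so the tertiary 7α-OH stays free.

**Compound list**
1 | methylglyoxal | CC(=O)C=O | starting material
2 | 2-(triphenylphosphoranylidene)propanal | CC(C=O)=P(c1ccccc1)(c1ccccc1)c1ccccc1 | starting material
3 | (E)-2-methyl-4-oxopent-2-enal | CC(=O)/C=C(\C)C=O | intermediate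
4 | methyl vinyl ketone | C=CC(C)=O | starting material
5 | 2-(triisopropylsilyloxy)buta-1,3-diene | C=CC(=C)O[Si](C(C)C)(C(C)C)C(C)C | intermediate
6 | (1R,6R)-6-acetyl-1-methyl-4-(triisopropylsilyloxy)cyclohex-3-ene-1-carbaldehyde | CC(=O)[C@@H]1CC(O[Si](C(C)C)(C(C)C)C(C)C)=CC[C@@]1(C)C=O | intermediate
7 | (triphenylphosphoranylidene)acetaldehyde | O=CC=P(c1ccccc1)(c1ccccc1)c1ccccc1 | starting material
8 | (E)-3-[(1S,6R)-6-acetyl-1-methyl-4-(triisopropylsilyloxy)cyclohex-3-en-1-yl]prop-2-enal | CC(=O)[C@@H]1CC(O[Si](C(C)C)(C(C)C)C(C)C)=CC[C@@]1(C)/C=C/C=O | intermediate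
9 | 3-[(1R,6R)-6-acetyl-1-methyl-4-(triisopropylsilyloxy)cyclohex-3-en-1-yl]propanal | CC(=O)[C@@H]1CC(O[Si](C(C)C)(C(C)C)C(C)C)=CC[C@@]1(C)CCC=O | intermediate
10 | 4α,10β-dimethyl-7-(triisopropylsilyloxy)-trans-octal-7-ene-3β,4β-diol | CC(C)[Si](C(C)C)(C(C)C)OC1=CC[C@@]2(C)CC[C@H](O)[C@](C)(O)[C@@H]2C1 | intermediate
11 | 7α,8α-epoxide of 10 (silyloxy epoxide) | CC(C)[Si](C(C)C)(C(C)C)O[C@]12O[C@H]1C[C@@]3(C)CC[C@H](O)[C@](C)(O)[C@@H]3C2 | intermediate
12 | 3β,4β-dihydroxy-8α-(triisopropylsilyloxy)-11,12,13-trinoreudesman-7-one | O=C1[C@@H](O[Si](C(C)C)(C(C)C)C(C)C)C[C@@]2(C)CC[C@H](O)[C@](C)(O)[C@@H]2C1 | intermediate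
13 | 3β,4β-(isopropylidenedioxy)-8α-(triisopropylsilyloxy)-11,12,13-trinoreudesman-7-one | O=C1[C@@H](O[Si](C(C)C)(C(C)C)C(C)C)C[C@@]2(C)CC[C@@H]3OC(C)(C)O[C@]3(C)[C@@H]2C1 | intermediate
14 | isopropenylmagnesium bromide | C=C(C)[Mg]Br | starting material
15 | 3β,4β-(isopropylidenedioxy)-8α-(triisopropylsilyloxy)eudesm-11-en-7α-ol | C=C(C)[C@@]1(O)C[C@@H]2[C@](C)(CC[C@@H]3OC(C)(C)O[C@]23C)C[C@@H]1O[Si](C(C)C)(C(C)C)C(C)C | intermediate
16 | 3β,4β-(isopropylidenedioxy)eudesm-11-ene-7α,8α-diol | C=C(C)[C@@]1(O)C[C@@H]2[C@](C)(CC[C@@H]3OC(C)(C)O[C@]23C)C[C@@H]1O | intermediate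
17 | 7α-hydroxy-3β,4β-(isopropylidenedioxy)eudesm-11-en-8-one | C=C(C)[C@@]1(O)C[C@@H]2[C@](C)(CC[C@@H]3OC(C)(C)O[C@]23C)CC1=O | intermediate
18 | 3β,4β,7α-trihydroxyeudesm-11-en-8-one | C=C(C)[C@@]1(O)C[C@@H]2[C@](C)(CC[C@H](O)[C@]2(C)O)CC1=O | intermediate
19 | 3β,4β-O-(1-methoxyethylidene) orthoacetate of 18 (orthoester carbon undefined) | C=C(C)[C@@]1(O)C[C@@H]2[C@](C)(CC[C@@H]3OC(C)(OC)O[C@]23C)CC1=O | intermediate
20 | 4β-acetoxy-3β,7α-dihydroxyeudesm-11-en-8-one | C=C(C)[C@@]1(O)C[C@@H]2[C@](C)(CC[C@H](O)[C@]2(C)OC(C)=O)CC1=O | intermediate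
21 | angelic acid | C/C=C(/C)C(=O)O | starting material
22 | 3β-angeloyloxy-4β-acetoxy-7α-hydroxyeudesm-11-en-8-one (CNP0381775.1) | C=C(C)[C@@]1(O)C[C@@H]2[C@](C)(CC[C@H](OC(=O)/C(C)=C\C)[C@]2(C)OC(C)=O)CC1=O | target

**Step count**
Total steps: 14. Longest linear sequence: 13 (steps 1 and 3–14; step 2 is the side branch).

**Steps most likely to fail**

Step 3. The ketone may compete with the aldehyde for the boron cation, which would erode regio- and enantiocontrol. The enol silane may also add to the bound aldehyde in Mukaiyama fashion.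
- The fallback takes the acetyl group out of the cycloaddition. It sets out from 5 and returns at 6.
- The same catalyst joins 5 to commercial ethyl (E)-3-methyl-4-oxobut-2-enoate F1. This belongs to the dienophile class on which this catalysis is established, and its ester is a much poorer ligand than a ketone. The product is ethyl (1R,6R)-6-formyl-6-methyl-3-(triisopropylsilyloxy)cyclohex-3-ene-1-carboxylate F2.
- NaBH4 (EtOH, 0 °C) reduces only the aldehyde to the hydroxy ester F3. This closes with loss of ethanol (cat. DBU if needed) to the trans-fused γ-lactone F4.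
- MeLi (1 equiv, THF, −78 °C) adds once to the lactone and gives, after quench, the keto alcohol F5, which is in equilibrium with its lactol.
- Dess–Martin oxidation (CH2Cl2, pyridine, rt) of the open form gives 6.

Step 6. The ketyl coupling may show poor diastereocontrol (trans-diol or the 3α,4α-cis arrangement), or the aldehyde may simply be reduced.
- The fallback replaces the reductive radical coupling by a polar umpolung closure followed by a separate reduction. It sets out from 9 and returns at 10.
- 3-Benzyl-5-(2-hydroxyethyl)-4-methylthiazolium chloride (20 mol %) with DBU (THF, 40 °C) effects an intramolecular crossed aldehyde–ketone benzoin reaction. The product is 4β-hydroxy-4α,10β-dimethyl-7-(triisopropylsilyloxy)-trans-octal-7-en-3-one F6.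
- Because this closure is reversible, it should settle on the isomer with equatorial C15.
- NaBH4 (MeOH, −20 °C) then delivers hydride axially from the α face and gives the equatorial 3β-alcohol, which is 10.

Step 13. The hemiorthoester may open towards O3, or the acetyl group may migrate from O4 to O3 before or during the angeloylation.
- The fallback reverses the order of the esters and masks O7. It sets out from 18 and returns at 22.
- The mixed-anhydride conditions of step 14 acylate the only secondary alcohol of 18 to give 3β-angeloyloxy-4β,7α-dihydroxyeudesm-11-en-8-one F7.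
- Et3SiOTf (1.1 equiv) with 2,6-lutidine (CH2Cl2, −78 °C) silylates the more accessible tertiary 7α-OH, since the 4β-OH is 1,3-diaxial to C14 and flanked by the angelate. This gives the 7-O-triethylsilyl ether F8.
- Ac2O, DMAP and Et3N (CH2Cl2, 40 °C) acetylate the remaining 4β-OH to give 4β-acetoxy-3β-angeloyloxy-7α-(triethylsilyloxy)eudesm-11-en-8-one F9.
- HF·pyridine (THF, 0 °C) removes the silyl group and gives 22.

**Further compounds**
F1 | step 3 | ethyl (E)-3-methyl-4-oxobut-2-enoate (commercial) | CCOC(=O)/C=C(\C)C=O
F2 | step 3 | ethyl (1R,6R)-6-formyl-6-methyl-3-(triisopropylsilyloxy)cyclohex-3-ene-1-carboxylate | CCOC(=O)[C@@H]1CC(O[Si](C(C)C)(C(C)C)C(C)C)=CC[C@@]1(C)C=O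
F3 | step 3 | ethyl 6-(hydroxymethyl)-6-methyl-3-(triisopropylsilyloxy)cyclohex-3-ene-1-carboxylate (configuration as F2) | CCOC(=O)[C@@H]1CC(O[Si](C(C)C)(C(C)C)C(C)C)=CC[C@@]1(C)CO
F4 | step 3 | trans-fused γ-lactone of F3 | O=C1OC[C@]2(C)CC=C(O[Si](C(C)C)(C(C)C)C(C)C)C[C@@H]12
F5 | step 3 | 1-[6-(hydroxymethyl)-6-methyl-3-(triisopropylsilyloxy)cyclohex-3-en-1-yl]ethanone (configuration as 6) | CC(=O)[C@@H]1CC(O[Si](C(C)C)(C(C)C)C(C)C)=CC[C@@]1(C)CO
F6 | step 6 | 4β-hydroxy-4α,10β-dimethyl-7-(triisopropylsilyloxy)-trans-octal-7-en-3-one | CC(C)[Si](C(C)C)(C(C)C)OC1=CC[C@@]2(C)CCC(=O)[C@](C)(O)[C@@H]2C1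
F7 | step 13 | 3β-angeloyloxy-4β,7α-dihydroxyeudesm-11-en-8-one | C=C(C)[C@@]1(O)C[C@@H]2[C@](C)(CC[C@H](OC(=O)/C(C)=C\C)[C@]2(C)O)CC1=O
F8 | step 13 | 3β-angeloyloxy-4β-hydroxy-7α-(triethylsilyloxy)eudesm-11-en-8-one | C=C(C)[C@@]1(O[Si](CC)(CC)CC)C[C@@H]2[C@](C)(CC[C@H](OC(=O)/C(C)=C\C)[C@]2(C)O)CC1=O
F9 | step 13 | 4β-acetoxy-3β-angeloyloxy-7α-(triethylsilyloxy)eudesm-11-en-8-one | C=C(C)[C@@]1(O[Si](CC)(CC)CC)C[C@@H]2[C@](C)(CC[C@H](OC(=O)/C(C)=C\C)[C@]2(C)OC(C)=O)CC1=O
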